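Eudesmane atom labels are used throughout: ring A = C1-C2-C3-C4-C5-C10, ring B = C5-C6-C7-C8-C9-C10, C14 on C10, C15 on C4, C11(=C13)-C12O2Me on C7, β = the face of C14. The enabling feature is the ring A path C10-C1-C2-C3(O) combined with a C8=C9 bond in ring B, which is the retron of an oxy-Cope shift; the adjacent C3/C4 oxygens with C14 para to C3 map onto 2-methoxy-4-methylphenol.
Retrosynthesis: C5-OOH and C4=C15 go back to a C4=C5 alkene; the C3 and C8 ester C-O bonds, C11-C12 and C11=C13 go back to a C3 ketone, a C8=C9 alkene and a C11 alcohol; C4-C15 goes back to a C4 ketal; then C1-C10 is cut while C3-C8 is rejoined (retro-oxy-Cope); last the vinyl bond C2-C3 and the Diels-Alder bonds C5-C6 and C7-C8.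
Forward: the bicyclo[2.2.2]octene that holds the future ring B is closed first by cycloaddition of the masked ortho-benzoquinone with an acrylate; ring A arises in the sigmatropic step, which also opens the bicycle to ring B; then follow C15 with the C4=C5 bond, the C8 oxygen, the acrylate, the C3 ester and finally the hydroperoxide.
Stereochemistry: C7 and C10 (cis) come from the endo cycloaddition relayed by the boat-like shift, the absolute sense from separation of the diastereomeric pantolactone esters; C8 from silicon delivery by a tether on C11 (cis to C7); C3 from hydride attack anti to C14; C5 from singlet-oxygen attack anti to C14.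

Key step: step 6

Assumption: the thermal cycloaddition is not expected to show a useful facial bias from the pantolactone ester, so the auxiliary serves as a covalent resolving handle; the two ortho/endo diastereomers are taken to be separable, and the one carried on is identified by X-ray crystallography against the known (R) centre of the lactone.
Remark on labels: in the bicyclic compounds the future eudesmane atoms are carbonyl/carbinol = C3, ketal = C4, bridgeheads = C5 and C8, ethano bridge = C6-C7, etheno bridge = C9=C10 (C14 on C10). IUPAC bicyclo numbers appear only in the names.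

Step 1
Reactants: 1 (R)-pantolactone; 2 acryloyl chloride
Product: 3 (R)-pantolactone acrylate
Conditions: Et3N, CH2Cl2, −20 → 0 °C
Reagents that add atoms: none
Why: Esterification of the secondary alcohol with the acid chloride under amine base is fast at low temperature, where the acrylate does not polymerise, and the (R) centre is not involved.

Step 2
Reactants: 4 2-methoxy-4-methylphenol; 3 (R)-pantolactone acrylate
Product: 6 ortho/endo (1S,4S,7S) keto ester cycloadduct, via masked ortho-benzoquinone 5 (not isolated)
Conditions: PhI(OAc)2, MeOH, 3 (3 equiv, excess recovered), slow addition of 4, rt → 50 °C; separation of the two endo diastereomers (SiO2, crystallisation)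
Reagents that add atoms: methanol CO
Why: Oxidative dearomatisation of the guaiacol in methanol gives dienone 5, which is trapped in a Diels–Alder reaction known to be ortho- and endo-selective with acrylates (ester carbon on C7, next to the bridgehead α to the ketone and syn to the new C9=C10 bond), so the three ring stereocentres are set relative to one another by the cycloaddition and in the absolute sense by separating the two diastereomeric pantolactone esters.

Step 3
Reactants: 6 ortho/endo keto ester cycloadduct; 7 vinylmagnesium bromide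
Product: 8 vinyl carbinol ester
Conditions: CeCl3 (dried), THF, −78 °C; sat. aq. NH4Cl
Reagents that add atoms: none
Why: 1,2-Addition of the organocerium reagent made from the Grignard reagent is selective for the ketone over the two ester carbonyls at −78 °C, and the nucleophile enters C3 from the face flanked by the sp2 etheno bridge, the less hindered side of bicyclo[2.2.2]octenones, which places the vinyl group syn to C9=C10 as the rearrangement demands.

Step 4
Reactants: 8 vinyl carbinol ester
Product: 9 bicyclic diol
Conditions: LiAlH4, THF, 0 °C; aqueous work-up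
Reagents that add atoms: none
Why: Hydride reduction of the ester (and of the lactone of the auxiliary) should give the C11 primary alcohol and release the auxiliary as a water-soluble triol, while ketal, tertiary alcohol and alkenes are inert to LiAlH4.

Step 5
Reactants: 9 bicyclic diol
Product: 10 TBDPS-protected 2-vinylbicyclo[2.2.2]oct-5-en-2-ol
Conditions: TBDPSCl, imidazole, CH2Cl2, 0 °C → rt
Reagents that add atoms: tert-butyl(chloro)diphenylsilane CC(C)(C)[Si](Cl)(c1ccccc1)c1ccccc1
Why: Silylation is selective for the primary over the hindered tertiary hydroxyl, and the TBDPS ether is chosen because it withstands KH in step 6 and aqueous acid in step 7.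

Step 6
Reactants: 10 TBDPS-protected 2-vinylbicyclo[2.2.2]oct-5-en-2-ol
Product: 13 cis-fused ketal ketone (5βH-eudesm-8-en-3-one skeleton), via potassium alkoxide 11 (not isolated), via potassium enolate 12 (not isolated)
Conditions: KH, 18-crown-6, THF, 0 → 65 °C; MeOH, −78 °C
Reagents that add atoms: none
Why: KH with 18-crown-6 gives the free potassium alkoxide 11, whose oxyanion weakens the adjacent C3–C8 bond so that the 1,5-diene C1=C2–C3–C8–C9=C10 undergoes a concerted [3,3]-sigmatropic shift (C3–C8 breaks, C1–C10 forms) to enolate 12, which is protonated on quench to ketone 13; this is the known anionic oxy-Cope rearrangement of 2-vinylbicyclo[2.2.2]oct-5-en-2-ols derived from masked ortho-benzoquinone adducts into cis-decalins. Ring A (C10–C1–C2–C3–C4–C5) is closed by the sigmatropic C1–C10 bond formation itself, through the boat-like six-membered transition state that the bicycle enforces, while the former bicycle is opened to ring B with the C8=C9 alkene. The new quaternary centre C10 is controlled by the bicyclic framework: the vinyl terminus can reach only the face of C10 turned toward the C3–C4 bridge, so C14 is pushed to the face that carries H-5 and the endo C7 substituent, which gives the cis ring fusion and the cis C7/C10 relation of the target. The step needs the vinyl group syn to the etheno bridge and the ortho/endo adduct, both fixed in steps 2 and 3, and because it is stereospecific the enantiopurity of 10 should pass unchanged into 13. The silyl ether and ketal are inert to the alkoxide, and the cold quench keeps the enolate from aldol reactions.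

Step 7
Reactants: 13 cis-fused ketal ketone
Product: 15 diosphenol (4-hydroxy-4-en-3-one), via cis-3,4-dione 14 (not isolated)
Conditions: TFA/H2O (9:1), CH2Cl2, 0 °C → rt
Reagents that add atoms: water O
Why: Acid hydrolysis of the dimethyl ketal gives dione 14, which enolises under the same conditions toward C5 to the conjugated, hydrogen-bonded diosphenol with a tetrasubstituted C4=C5 bond (the tautomer preferred by ring-fused 3,4-diones), which erases the C5 centre as planned while the TBDPS ether tolerates the short acid exposure.

Step 8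
Reactants: 15 diosphenol
Product: 16 enol triflate
Conditions: PhNTf2, Et3N, DMAP (cat.), CH2Cl2, 0 °C → rt
Reagents that add atoms: N-phenylbis(trifluoromethanesulfonimide) O=S(=O)(N(c1ccccc1)S(=O)(=O)C(F)(F)F)C(F)(F)F
Why: O-Triflation of the acidic enol (enol triflate formation) is unambiguous because the diosphenol anion carries its charge on the C4 oxygen and no other free hydroxyl is present.

Step 9
Reactants: 16 enol triflate
Product: 17 silyl-protected 4-methyl dienone
Conditions: trimethylboroxine, PdCl2(dppf), K3PO4, 1,4-dioxane, 90 °C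
Reagents that add atoms: trimethylboroxine CB1OB(C)OB(C)O1
Why: Suzuki–Miyaura coupling of the electron-poor α-triflyloxy enone delivers the C15 methyl to C4 with the C4=C5 bond already fixed, so neither a Grignard addition nor a regioselective dehydration is needed.

Step 10
Reactants: 17 silyl-protected 4-methyl dienone
Product: 18 homoallylic alcohol
Conditions: TBAF, THF, 0 °C → rt
Reagents that add atoms: none
Why: Fluoride-induced desilylation frees the homoallylic C11 hydroxyl that anchors the tether of the next step and touches neither the enone nor the ring alkene.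

Step 11
Reactants: 18 homoallylic alcohol
Product: 21 8β,11-diol, via dimethylsilyl ether 19 (not isolated), via cyclic siloxane 20 (not isolated)
Conditions: (HMe2Si)2NH, 50 °C, then evaporation; H2PtCl6·6H2O (cat.), THF, 60 °C; 30% H2O2, KF, KHCO3, THF/MeOH, rt
Reagents that add atoms: hydrogen peroxide OO (the silicon of 19 and 20 comes from 1,1,3,3-tetramethyldisilazane C[SiH](C)N[SiH](C)C and is lost again)
Why: Intramolecular hydrosilylation of a homoallylic alcohol followed by Tamao–Fleming oxidation: the O–SiMe2H tether on the β-oriented C11 can reach only the near alkene carbon C8 (five-membered oxasilolane) and only from the β face, Si–H adds syn, and the oxidation replaces C–Si by C–OH with retention, so the 8β-hydroxyl cis to the C7 substituent should result with fixed regiochemistry, while the tetrasubstituted enone is neither hydrosilylated nor epoxidised by the bicarbonate-buffered peroxide.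

Step 12
Reactants: 21 8β,11-diol
Product: 22 β-hydroxy aldehyde
Conditions: TEMPO (cat.), PhI(OAc)2, CH2Cl2, rt
Reagents that add atoms: none
Why: The oxoammonium oxidation is selective for the primary over the hindered axial secondary alcohol and stops at the aldehyde under non-basic conditions, so C7 keeps its configuration.

Step 13
Reactants: 22 β-hydroxy aldehyde
Product: 23 alkynol
Conditions: dimethyl (1-diazo-2-oxopropyl)phosphonate, K2CO3, MeOH, 0 °C → rt
Reagents that add atoms: dimethyl (1-diazo-2-oxopropyl)phosphonate CC(=O)C(=[N+]=[N-])P(=O)(OC)OC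
Why: Seyferth–Gilbert homologation with the Ohira–Bestmann reagent turns the aldehyde into the terminal alkyne (C13 from the reagent) under mild carbonate conditions in which a β-hydroxyl is too poor a leaving group for elimination, and since the equatorial C7 configuration is the thermodynamically preferred one, reversible enolisation of the aldehyde does no harm.

Step 14
Reactants: 23 alkynol
Product: 24 alkynyl acetate
Conditions: Ac2O, pyridine, DMAP, CH2Cl2, rt
Reagents that add atoms: acetic anhydride CC(=O)OC(C)=O
Why: DMAP-catalysed acylation esterifies the axial 8β-hydroxyl while C3 is still a ketone, which differentiates the two ring oxygens without protecting groups.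

Step 15
Reactants: 24 alkynyl acetate
Product: 25 acrylate enone
Conditions: Pd(OAc)2 (cat.), 2-(diphenylphosphino)pyridine, CH3SO3H (cat.), CO (10 bar), MeOH/CH2Cl2, 45 °C
Reagents that add atoms: carbon monoxide [C-]#[O+]; methanol CO
Why: Palladium-catalysed Markovnikov hydromethoxycarbonylation of terminal alkynes with the pyridylphosphine/acid catalyst places the ester carbon C12 on the internal carbon C11 and gives the 2-substituted acrylate directly, and with O8 acetylated no lactone can close.

Step 16
Reactants: 25 acrylate enone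
Product: 26 3β-allylic alcohol
Conditions: NaBH4, CeCl3·7H2O, MeOH, −40 → 0 °C
Reagents that add atoms: none
Why: Luche reduction reduces the enone carbonyl 1,2 without touching the acrylate or the esters, and hydride adds axially from the α face, anti to the axial C14 methyl, as is usual for 4-methyl-Δ4-3-ketones of this ring system, to give the pseudo-equatorial 3β-alcohol.

Step 17
Reactants: 26 3β-allylic alcohol
Product: 27 3β-isobutyrate
Conditions: i-PrCOCl, pyridine, DMAP (cat.), CH2Cl2, 0 °C → rt
Reagents that add atoms: 2-methylpropanoyl chloride CC(C)C(=O)Cl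
Why: Acylation of the unhindered allylic alcohol with the acid chloride proceeds at oxygen with retention at C3.

Step 18
Reactants: 27 3β-isobutyrate
Product: 28 CNP0244758.1 (target)
Conditions: O2, hν (visible), tetraphenylporphyrin (cat.), CH2Cl2, −20 °C; no reductive work-up
Reagents that add atoms: dioxygen O=O
Why: Schenck ene reaction: singlet oxygen attacks only the electron-rich tetrasubstituted C4=C5 bond, from the α face anti to the axial C14 methyl and the 3β-ester, where the only allylic hydrogens that are both aligned and unactivated are those of C15 (H-6α is equatorial, H-3α is geminal to the acyloxy group), so oxygen should bond to C5 and the double bond shift to C4=C15, which sets the 5α-hydroperoxide.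

Compound list
1 | (R)-pantolactone | CC1(C)COC(=O)[C@@H]1O | starting material
2 | acryloyl chloride | C=CC(=O)Cl | starting material
3 | (3R)-4,4-dimethyl-2-oxooxolan-3-yl prop-2-enoate ((R)-pantolactone acrylate) | C=CC(=O)O[C@H]1C(=O)OCC1(C)C | intermediate
4 | 2-methoxy-4-methylphenol | COc1cc(C)ccc1O | starting material
5 | 6,6-dimethoxy-4-methylcyclohexa-2,4-dien-1-one (masked ortho-benzoquinone) | COC1(OC)C=C(C)C=CC1=O | intermediate (not isolated)
6 | (3R)-4,4-dimethyl-2-oxooxolan-3-yl (1S,4S,7S)-3,3-dimethoxy-5-methyl-2-oxobicyclo[2.2.2]oct-5-ene-7-carboxylate (7-endo, ester syn to the C5=C6 bridge) | O=C1C(OC)(OC)[C@H]2C[C@H](C(=O)O[C@H]3C(=O)OCC3(C)C)[C@@H]1C=C2C | intermediate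
7 | vinylmagnesium bromide | C=C[Mg]Br | starting material
8 | (3R)-4,4-dimethyl-2-oxooxolan-3-yl (1S,2R,4S,7S)-2-ethenyl-2-hydroxy-3,3-dimethoxy-5-methylbicyclo[2.2.2]oct-5-ene-7-carboxylate (vinyl syn to the C5=C6 bridge) | C=C[C@]1(O)C(OC)(OC)[C@H]2C[C@H](C(=O)O[C@H]3C(=O)OCC3(C)C)[C@@H]1C=C2C | intermediate
9 | (1S,2R,4S,7S)-2-ethenyl-7-(hydroxymethyl)-3,3-dimethoxy-5-methylbicyclo[2.2.2]oct-5-en-2-ol | C=C[C@]1(O)C(OC)(OC)[C@H]2C[C@H](CO)[C@@H]1C=C2C | intermediate
10 | (1S,2R,4S,7S)-7-[(tert-butyldiphenylsilyl)oxymethyl]-2-ethenyl-3,3-dimethoxy-5-methylbicyclo[2.2.2]oct-5-en-2-ol | C=C[C@]1(O)C(OC)(OC)[C@H]2C[C@H](CO[Si](c3ccccc3)(c4ccccc4)C(C)(C)C)[C@@H]1C=C2C | intermediate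
11 | potassium alkoxide of 10 | C=C[C@]1([O-])C(OC)(OC)[C@H]2C[C@H](CO[Si](c3ccccc3)(c4ccccc4)C(C)(C)C)[C@@H]1C=C2C.[K+] | intermediate (not isolated)
12 | potassium C2=C3 enolate of 13 | CC(C)(C)[Si](c3ccccc3)(c4ccccc4)OC[C@H]1C[C@@H]2C(OC)(OC)C([O-])=CC[C@]2(C)C=C1.[K+] | intermediate (not isolated)
13 | 11-[(tert-butyldiphenylsilyl)oxy]-4,4-dimethoxy-12,13,15-trinor-5βH-eudesm-8-en-3-one (cis-decalin, 7β-CH2OSi, 10β-CH3) | CC(C)(C)[Si](c3ccccc3)(c4ccccc4)OC[C@H]1C[C@@H]2C(OC)(OC)C(=O)CC[C@]2(C)C=C1 | intermediate
14 | 11-[(tert-butyldiphenylsilyl)oxy]-12,13,15-trinor-5βH-eudesm-8-ene-3,4-dione (as first formed) | CC(C)(C)[Si](c3ccccc3)(c4ccccc4)OC[C@H]1C[C@@H]2C(=O)C(=O)CC[C@]2(C)C=C1 | intermediate (not isolated)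
15 | 11-[(tert-butyldiphenylsilyl)oxy]-4-hydroxy-12,13,15-trinoreudesma-4,8-dien-3-one | CC(C)(C)[Si](c3ccccc3)(c4ccccc4)OC[C@H]1CC2=C(O)C(=O)CC[C@]2(C)C=C1 | intermediate
16 | 11-[(tert-butyldiphenylsilyl)oxy]-3-oxo-12,13,15-trinoreudesma-4,8-dien-4-yl trifluoromethanesulfonate | CC(C)(C)[Si](c3ccccc3)(c4ccccc4)OC[C@H]1CC2=C(OS(=O)(=O)C(F)(F)F)C(=O)CC[C@]2(C)C=C1 | intermediate
17 | 11-[(tert-butyldiphenylsilyl)oxy]-12,13-dinoreudesma-4,8-dien-3-one | CC(C)(C)[Si](c3ccccc3)(c4ccccc4)OC[C@H]1CC2=C(C)C(=O)CC[C@]2(C)C=C1 | intermediate
18 | 11-hydroxy-12,13-dinoreudesma-4,8-dien-3-one | OC[C@H]1CC2=C(C)C(=O)CC[C@]2(C)C=C1 | intermediate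
19 | 11-(dimethylsilyloxy)-12,13-dinoreudesma-4,8-dien-3-one | C[SiH](C)OC[C@H]1CC2=C(C)C(=O)CC[C@]2(C)C=C1 | intermediate (not isolated)
20 | cyclic siloxane: 2,2-dimethyl-1-oxa-2-silacyclopentane cis-fused at C7–C8 (Si on C8β, O on C11) of 12,13-dinoreudesm-4-en-3-one | C[Si]3(C)OC[C@H]1CC2=C(C)C(=O)CC[C@]2(C)C[C@H]13 | intermediate (not isolated)
21 | 8β,11-dihydroxy-12,13-dinoreudesm-4-en-3-one | OC[C@H]1CC2=C(C)C(=O)CC[C@]2(C)C[C@H]1O | intermediate
22 | 8β-hydroxy-3-oxo-12,13-dinoreudesm-4-en-11-al | O=C[C@H]1CC2=C(C)C(=O)CC[C@]2(C)C[C@H]1O | intermediate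
23 | 8β-hydroxy-12-noreudesm-4-en-11(13)-yn-3-one | C#C[C@H]1CC2=C(C)C(=O)CC[C@]2(C)C[C@H]1O | intermediate
24 | 3-oxo-12-noreudesm-4-en-11(13)-yn-8β-yl acetate | C#C[C@H]1CC2=C(C)C(=O)CC[C@]2(C)C[C@H]1OC(C)=O | intermediate
25 | methyl 8β-acetoxy-3-oxoeudesma-4,11(13)-dien-12-oate | C=C(C(=O)OC)[C@H]1CC2=C(C)C(=O)CC[C@]2(C)C[C@H]1OC(C)=O | intermediate
26 | methyl 8β-acetoxy-3β-hydroxyeudesma-4,11(13)-dien-12-oate | C=C(C(=O)OC)[C@H]1CC2=C(C)[C@@H](O)CC[C@]2(C)C[C@H]1OC(C)=O | intermediate
27 | methyl 8β-acetoxy-3β-(2-methylpropanoyloxy)eudesma-4,11(13)-dien-12-oate | C=C(C(=O)OC)[C@H]1CC2=C(C)[C@@H](OC(=O)C(C)C)CC[C@]2(C)C[C@H]1OC(C)=O | intermediate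
28 | methyl (3S,5S,7R,8R,10R)-8-acetoxy-5-hydroperoxy-3-(2-methylpropanoyloxy)eudesma-4(15),11(13)-dien-12-oate (3β-ester, 5α-OOH, 8β-OAc, 10β-CH3; CNP0244758.1) | C=C(C(=O)OC)[C@H]1C[C@@]2(OO)C(=C)[C@@H](OC(=O)C(C)C)CC[C@]2(C)C[C@H]1OC(C)=O | target

Total step count: 18. Longest linear sequence: 18 steps (1 → 28; 17 from 4).

Steps most likely to fail

Step 2. The two endo diastereomers may co-elute or co-crystallise, and dimerisation of the dienone may outrun the cycloaddition when only a few equivalents of the chiral acrylate are present. Fallback: setting out from 4, the oxidation is run in methanol with a large excess of methyl acrylate to give the racemic methyl ester F1. Vinylcerium addition as in step 3 gives the racemic carbinol F2, and LiAlH4 gives the racemic diol, that is 9 together with its mirror-image diol F3. Esterification of the primary hydroxyl with (S)-O-methylmandelic acid (DCC, DMAP) gives two diastereomeric esters; the (S)-O-methylmandelate of 9 F4 is separated by chromatography or crystallisation and cleaved with K2CO3/MeOH, which comes back to the route at 9.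

Step 7. The ketal flanked by a ketone may resist hydrolysis, and acid strong enough to open it may strip the silyl ether or protonate the ring alkene. Fallback: setting out from 13, excess SmI2 in THF/MeOH removes both methoxy groups reductively to give the cis-fused 3-ketone F5. Enolisation toward C4, the direction preferred by cis-fused 3-ketones, under equilibrating conditions (TMSCl, NaI, Et3N, MeCN) gives the silyl enol ether F6, and Saegusa–Ito oxidation with Pd(OAc)2 gives the unsubstituted enone F7. Iodination (I2, pyridine) gives the 4-iodo enone F8, and Suzuki–Miyaura coupling with trimethylboroxine (PdCl2(dppf), K3PO4) comes back to the route at 17.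

Step 11. Addition of the tethered Si–H across the hindered ring alkene on the β face next to C14 may be slow, and platinum hydride may instead move the double bond. Fallback: setting out from 18, Boc2O/DMAP gives the homoallylic tert-butyl carbonate F9. IBr in toluene/CH2Cl2 at −80 °C closes the six-membered cyclic iodocarbonate F10, with the carbonate oxygen delivered to C8 from the β face and iodine anti on C9. Bu3SnH/AIBN removes the iodine to give the cyclic carbonate F11, and K2CO3/MeOH cleaves it, which comes back to the route at 21.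

Further compounds
F1 | step 2 | racemic methyl 3,3-dimethoxy-5-methyl-2-oxobicyclo[2.2.2]oct-5-ene-7-endo-carboxylate (one enantiomer drawn) | O=C1C(OC)(OC)[C@H]2C[C@H](C(=O)OC)[C@@H]1C=C2C
F2 | step 2 | racemic methyl 2-ethenyl-2-hydroxy-3,3-dimethoxy-5-methylbicyclo[2.2.2]oct-5-ene-7-endo-carboxylate (one enantiomer drawn) | C=C[C@]1(O)C(OC)(OC)[C@H]2C[C@H](C(=O)OC)[C@@H]1C=C2C
F3 | step 2 | mirror image of diol 9, (1R,2S,4R,7R), formed with 9 as the racemate | C=C[C@@]1(O)C(OC)(OC)[C@@H]2C[C@@H](CO)[C@H]1C=C2C
F4 | step 2 | (S)-2-methoxy-2-phenylacetate (O-methylmandelate) of the primary hydroxyl of 9 | C=C[C@]1(O)C(OC)(OC)[C@H]2C[C@H](COC(=O)[C@@H](OC)c3ccccc3)[C@@H]1C=C2C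
F5 | step 7 | 11-[(tert-butyldiphenylsilyl)oxy]-12,13,15-trinor-5βH-eudesm-8-en-3-one | CC(C)(C)[Si](c3ccccc3)(c4ccccc4)OC[C@H]1C[C@@H]2CC(=O)CC[C@]2(C)C=C1
F6 | step 7 | 3-(trimethylsilyloxy)-11-[(tert-butyldiphenylsilyl)oxy]-12,13,15-trinor-5βH-eudesma-3,8-diene | CC(C)(C)[Si](c3ccccc3)(c4ccccc4)OC[C@H]1C[C@@H]2C=C(O[Si](C)(C)C)CC[C@]2(C)C=C1
F7 | step 7 | 11-[(tert-butyldiphenylsilyl)oxy]-12,13,15-trinoreudesma-4,8-dien-3-one | CC(C)(C)[Si](c3ccccc3)(c4ccccc4)OC[C@H]1CC2=CC(=O)CC[C@]2(C)C=C1
F8 | step 7 | 4-iodo-11-[(tert-butyldiphenylsilyl)oxy]-12,13,15-trinoreudesma-4,8-dien-3-one | CC(C)(C)[Si](c3ccccc3)(c4ccccc4)OC[C@H]1CC2=C(I)C(=O)CC[C@]2(C)C=C1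
F9 | step 11 | tert-butyl carbonate of 18 at O11 | CC(C)(C)OC(=O)OC[C@H]1CC2=C(C)C(=O)CC[C@]2(C)C=C1
F10 | step 11 | 8β,11-cyclic carbonate of 9α-iodo-8β,11-dihydroxy-12,13-dinoreudesm-4-en-3-one | O=C3OC[C@H]1CC2=C(C)C(=O)CC[C@]2(C)[C@H](I)[C@H]1O3
F11 | step 11 | 8β,11-cyclic carbonate of 21 | O=C3OC[C@H]1CC2=C(C)C(=O)CC[C@]2(C)C[C@H]1O3
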